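## Analysis of the target

The target is a 1,4-naphthoquinone. Ring A is a benzene ring with methoxy groups on C5, C7 and C8 and a single hydrogen on C6. Ring B is the quinone ring: carbonyls at C1 (bonded to C8a) and C4 (bonded to C4a), an enolic hydroxyl on C3, and a CH2–CH(OAc)–CH3 chain on C2. The only stereocentre is the acetoxy-bearing carbon of the chain (S); it is separated from the ring by one methylene and relates to no other centre. Sensitive features are the acidic enol (a vinylogous carboxylic acid), the electrophilic and redox-active quinone, and the secondary acetate. The acetate sits beta to a methylene that is vinylogously acidified through C2=C3–C4=O, so base can cause elimination. The methoxy groups on C5 and C8 are peri to carbonyls and would be cleaved by strong Lewis acids. The main difficulty is regiochemical: ring A is unsymmetrical, so the chain must end up on the ring B carbon next to C1 (the C8a side, near the C7/C8 dimethoxy pair) and the oxygen on the carbon next to C4. The strategy rests on the fact that C2 is alpha to C1(=O) and C3 is alpha to C4(=O), with C1 and C4 on adjacent ring A carbons. The C2–C3 bond is therefore the bond between the two enolate carbons of a 1,2-diacylbenzene.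

## Retrosynthetic reasoning

Target 16 is traced back to diol 14 by removing the acetyl group, then to silyl ether 13 and to the C3 methyl ether 12. The acetate goes on last because an ester would not survive the strong base of the ring-forming step. The enol stays masked as a vinylogous methyl ester so that ring B can be built from an alpha-methoxy ketone.

Quinone 12 is cut at C2–C3. This is the only ring B bond whose two ends are both alpha to a carbonyl, and cutting it gives diketone 9, in which every ring A substituent is already in place. Each ketone of 9 has alpha-hydrogens on one side only, so there is no regiochemical choice in enolisation or in ring closure. The forward reaction must remove two protons, remove two electrons, join the two enolate carbons (via bis-enolate 10), and then take the dihydroquinone 11 up to the quinone.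

Diketone 9 is cut at C3–C4, between the methoxymethyl carbon and its carbonyl, giving keto aldehyde 7 by way of carbinol 8. Adding a one-carbon methoxymethyl nucleophile to an aldehyde and re-oxidising is simpler than acylating an arene that already carries a ketone. The forward step needs chemoselectivity for the formyl group over the hindered ketone.

Keto aldehyde 7 is cut at the aryl–acyl bond (C1–C8a of the target), giving aldehyde 4 and amide 3. In 4 the carbon to be acylated is C6 (benzaldehyde numbering), the only hydrogen ortho to the formyl group, and it also has a methoxy neighbour. A temporarily masked formyl group (intermediates 5 and 6) can direct metalation there. Aldehyde 4 is commercial and carries the full oxygen pattern of ring A.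

Amide 3 goes back through hydroxy amide 2 to lactone 1. The lactone supplies all five chain carbons and the stereocentre with the correct configuration, gamma to the acyl carbon, so no stereocentre has to be created in the route.

## Alternatives that were turned down

Alternative 1: Ring B from a Diels–Alder reaction. The bonds C4–C4a and C1–C8a are cut. The diene A1, 2-(tert-butyldimethylsilyloxy)-3-[(S)-2-(tert-butyldimethylsilyloxy)propyl]buta-1,3-diene, would add to the unsubstituted double bond of 2-methoxy-1,4-benzoquinone A2 to give the cis-fused adduct A3.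
- For: the cycloaddition is a dependable, well-understood way to form the ring, needs no strong base, and in that respect is stronger than the chosen ring closure.
- Against: the orientation depends only on the electronic difference between the two carbonyls of A2 and on the silyloxy group of A1, which the neighbouring alkyl group partly opposes. The regioisomer with the ring A methoxy on C6 instead of C7 is therefore expected as well. A3 is also far from the target's oxidation level: ring A has to be aromatised and methylated twice, and the two ring B methylenes have to be oxidised to carbonyls. A1 needs several steps of its own, and two silyl ethers must be told apart.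
- Comparison: the chosen route takes the ring A pattern unambiguously from aldehyde 4 and reaches the quinone oxidation level in the ring-forming step, with fewer steps overall.

Alternative 2: Rearrangement of an alkylidene isochromanedione. The bond C1–C2 is cut. In 5,7,8-trimethoxy-3-[(S)-3-(tert-butyldimethylsilyloxy)butylidene]isochromane-1,4-dione A4, C1 is the lactone carbonyl and C2 is the exocyclic alkene carbon. An alkoxide would open the lactone, and the diketone enolate set free would attack the new ester (Claisen condensation) to give the silyl-protected hydroxyquinone A5, which is the same compound as 13.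
- For: this is two-electron carbonyl chemistry driven by formation of the stabilised hydroxyquinone anion, so the key step is at least as reliable as the chosen one. The C3 oxygen arrives free, which saves the ether hydrolysis.
- Against: A4 combines a vicinal dicarbonyl unit, an enol lactone and an ortho carboxyl on the pentasubstituted arene. Making it needs a regiodefined isochromanedione and a condensation with a beta-silyloxy aldehyde that eliminates silanol easily. In A4 the chain methylene is vinylogously acidic, so the same elimination threatens under the alkoxide.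
- Comparison: the weak point is the precursor, not the ring closure. The chosen diketone 9 is reached in five steps from two commercial compounds, which A4 cannot match.

Alternative 3: Cyclobutenone ring expansion. The bond C1–C8a is cut. The aryllithium from 1-bromo-2,4,5-trimethoxybenzene A6 would add to 3-isopropoxy-4-[(S)-2-(tert-butyldimethylsilyloxy)propyl]cyclobut-3-ene-1,2-dione A7 to give the 4-aryl-4-hydroxycyclobutenone A8. Heating A8 would open the four-membered ring to an aryl vinylketene, which closes onto the free ortho carbon and tautomerises to the hydroquinone A9.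
- For: this is the best-precedented route to 2-alkyl-3-alkoxy naphthoquinones and is convergent. Halogen–lithium exchange on A6 fixes the ring A regiochemistry without any competition between ring hydrogens, which is stronger than the directed metalation of the chosen route.
- Against: A7 needs a 2-silyloxypropyl group attached to a squaric ester. The obvious nucleophile is a beta-oxygenated organometallic that eliminates readily, and ways round this cost steps. The ring expansion needs about 140 °C, and A9 must still be oxidised and its isopropyl ether cleaved.
- Comparison: stronger on precedent and ring A control. The chosen route instead uses a chiral fragment (3) that needs no beta-oxygenated carbanion, forms the quinone directly, and is shorter.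

Key step: step 6

Remark on the chemistry: the coupling precursor 9 is a pentan-1-one with the silyloxy group on C4, all five chain carbons coming from lactone 1. Only this chain length puts a 2-oxypropyl group on C2 of the quinone.

## Route

Step 1
Reactants: 1 (S)-γ-valerolactone
Product: 2 (S)-4-hydroxy-N-methoxy-N-methylpentanamide
Conditions: MeNH(OMe)·HCl, AlMe3, CH2Cl2, 0 °C → rt
Reagents that add atoms: N,O-dimethylhydroxylamine hydrochloride, CNOC.Cl
Why: Weinreb aminolysis of a lactone; the aluminium amide attacks the acyl carbon only, so the carbinol centre keeps the S configuration of 1. Compound 2 should be silylated at once because it can relactonise.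

Step 2
Reactants: 2 (S)-4-hydroxy-N-methoxy-N-methylpentanamide
Product: 3 (S)-4-(tert-butyldimethylsilyloxy)-N-methoxy-N-methylpentanamide
Conditions: TBSCl, imidazole, DMF, rt
Reagents that add atoms: tert-butyldimethylsilyl chloride, CC(C)(C)[Si](C)(C)Cl
Why: Standard silylation of a secondary alcohol; the silyl ether blocks relactonisation and should tolerate organolithiums, amide bases and CuCl2 later on.

Step 3
Reactants: 4 2,4,5-trimethoxybenzaldehyde; 3 (S)-4-(tert-butyldimethylsilyloxy)-N-methoxy-N-methylpentanamide
Product: 7 3,4,6-trimethoxy-2-[(S)-4-(tert-butyldimethylsilyloxy)pentanoyl]benzaldehyde, via lithium amino alkoxide 5 (not isolated), via ortho-lithiated amino alkoxide 6 (not isolated)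
Conditions: LiN(Me)CH2CH2NMe2 (from MeNHCH2CH2NMe2 and n-BuLi), THF, −20 °C; n-BuLi, −20 °C; then 3 (excess), −78 → 0 °C; aq. NH4Cl
Reagents that add atoms: none
Why: Directed ortho-metalation through an alpha-amino alkoxide formed in situ, followed by Weinreb ketone synthesis. The chelating side arm of 5 and the methoxy group on C5 together direct butyllithium to C6, the only hydrogen ortho to the masked formyl group; the other ring hydrogen lies between two methoxy groups, which are weaker directors. Acylation of 6 by 3 stops at the chelated tetrahedral adduct, and aqueous work-up releases the ketone and the aldehyde together; 3 is used in excess because surplus n-BuLi consumes part of it.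

Step 4
Reactants: 7 3,4,6-trimethoxy-2-[(S)-4-(tert-butyldimethylsilyloxy)pentanoyl]benzaldehyde
Product: 8 (4S)-4-(tert-butyldimethylsilyloxy)-1-[2-(1-hydroxy-2-methoxyethyl)-3,5,6-trimethoxyphenyl]pentan-1-one
Conditions: MeOCH2MgCl (freshly made from MeOCH2Cl, Mg, cat. HgCl2, THF, −20 °C), THF, −40 → −20 °C; aq. NH4Cl
Reagents that add atoms: methoxymethylmagnesium chloride, COC[Mg]Cl (made from chloromethyl methyl ether, COCCl, and Mg)
Why: Grignard addition to the formyl group, which is far more electrophilic than the twisted, doubly ortho-substituted aryl ketone; the alkoxide formed can close onto that ketone as a hemiketal and shield it. Compound 8 should form as a mixture of carbinol epimers in equilibrium with its cyclic hemiketal, which does not matter because the carbinol is oxidised next.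

Step 5
Reactants: 8 (4S)-4-(tert-butyldimethylsilyloxy)-1-[2-(1-hydroxy-2-methoxyethyl)-3,5,6-trimethoxyphenyl]pentan-1-one
Product: 9 (S)-4-(tert-butyldimethylsilyloxy)-1-[3,5,6-trimethoxy-2-(methoxyacetyl)phenyl]pentan-1-one
Conditions: Dess–Martin periodinane, NaHCO3, CH2Cl2, 0 °C → rt
Reagents that add atoms: none
Why: Dess–Martin oxidation of the secondary benzylic alcohol through the open hydroxy ketone form; the buffered, non-basic medium should avoid aldol cyclisation of the 1,2-diacylbenzene.

Step 6
Reactants: 9 (S)-4-(tert-butyldimethylsilyloxy)-1-[3,5,6-trimethoxy-2-(methoxyacetyl)phenyl]pentan-1-one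
Product: 12 3,5,7,8-tetramethoxy-2-[(S)-2-(tert-butyldimethylsilyloxy)propyl]-1,4-naphthoquinone, via dilithium bis-enolate 10 (not isolated), via 2,3-dihydronaphthoquinone 11 (not isolated)
Conditions: lithium diisopropylamide (2.4 equiv), THF, −78 °C, 9 added slowly to the base; CuCl2 (5 equiv), DMF, −78 → 0 °C; then Et3N, rt
Reagents that add atoms: none
Why: Proposed new method: each ketone of 9 has alpha-hydrogens on one side only, so two equivalents of lithium diisopropylamide can give the single dilithium bis-enolate 10, and slow addition of 9 to cold excess base is meant to complete the second deprotonation before the first enolate attacks the neighbouring carbonyl in an aldol reaction. CuCl2 (divalent copper) takes one electron from an enolate to give an alpha-keto radical, which attacks the alpha-carbon of the second enolate, and a second electron transfer gives the 1,4-diketone 11; an alpha-chloro ketone formed by chlorine transfer would be displaced by the remaining enolate with the same result. The closest known reaction type is the intramolecular oxidative coupling of ketone bis-enolates with CuCl2 or FeCl3, or of bis(silyl enol ethers) with (NH4)2Ce(NO3)6, to cyclic 1,4-diketones, which has not been shown for a 1,2-diacylbenzene closing to a naphthoquinone. Ring B closes in a 6-endo-trig mode with respect to the accepting enolate double bond C3=C4; this is preferred over 5-exo attack at the oxygen-bearing carbon C4 because the radical adds to the nucleophilic alpha-carbon and leaves a stabilised aryl ketyl. The stereocentres formed at C2 and C3 of 11 need no control, since amine-assisted enolisation to the 1,4-naphthalenediol and oxidation by the remaining CuCl2 make both carbons trigonal in 12, and the silyloxy-bearing carbon is separated from the nearest enolate carbon by a methylene and is untouched. The selectivity needed is coupling within one molecule over aldol closure and over coupling between molecules; the ortho arrangement holds the two enolate carbons four atoms apart, and full double enolisation before the oxidant arrives removes the free carbonyl that the aldol reaction needs.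

Step 7
Reactants: 12 3,5,7,8-tetramethoxy-2-[(S)-2-(tert-butyldimethylsilyloxy)propyl]-1,4-naphthoquinone
Product: 13 3-hydroxy-5,7,8-trimethoxy-2-[(S)-2-(tert-butyldimethylsilyloxy)propyl]-1,4-naphthoquinone
Conditions: NaOH (aq.), THF/MeOH, rt; then 1 M HCl
Reagents that add atoms: sodium hydroxide, [Na+].[OH-]
Why: Addition–elimination of hydroxide at C3 of a 2-alkoxy-1,4-naphthoquinone (saponification of a vinylogous ester), driven by formation of the stabilised hydroxyquinone anion. The aryl methyl ethers and the silyl ether should be inert to dilute hydroxide at room temperature.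

Step 8
Reactants: 13 3-hydroxy-5,7,8-trimethoxy-2-[(S)-2-(tert-butyldimethylsilyloxy)propyl]-1,4-naphthoquinone
Product: 14 3-hydroxy-2-[(S)-2-hydroxypropyl]-5,7,8-trimethoxy-1,4-naphthoquinone
Conditions: HF (aq.), MeCN, 0 °C → rt
Reagents that add atoms: none
Why: Acid-mediated cleavage of a secondary silyl ether; the non-basic medium keeps the quinone and the side-chain methylene away from base, and the C–O bond of the stereocentre is not broken.

Step 9
Reactants: 14 3-hydroxy-2-[(S)-2-hydroxypropyl]-5,7,8-trimethoxy-1,4-naphthoquinone
Product: 16 (S)-1-(3-hydroxy-5,7,8-trimethoxy-1,4-dioxo-1,4-dihydronaphthalen-2-yl)propan-2-yl acetate, via diacetate 15 (not isolated)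
Conditions: Ac2O, pyridine, DMAP (cat.), CH2Cl2, 0 °C → rt; then MeOH, aq. NaHCO3, rt; acidify
Reagents that add atoms: acetic anhydride, CC(=O)OC(C)=O
Why: Acetylation of both hydroxyl groups, then selective methanolysis: the enol acetate of a 2-hydroxy-1,4-naphthoquinone is a vinylogous mixed anhydride and should be cleaved by bicarbonate in methanol, conditions under which the secondary alkyl acetate is stable. Acylation takes place at oxygen, so the S configuration is kept.

## Compound list

1 | (S)-γ-valerolactone | C[C@H]1CCC(=O)O1 | starting material
2 | (S)-4-hydroxy-N-methoxy-N-methylpentanamide | CON(C)C(=O)CC[C@H](C)O | intermediate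
3 | (S)-4-(tert-butyldimethylsilyloxy)-N-methoxy-N-methylpentanamide | CON(C)C(=O)CC[C@H](C)O[Si](C)(C)C(C)(C)C | intermediate
4 | 2,4,5-trimethoxybenzaldehyde | COc1cc(OC)c(C=O)cc1OC | starting material
5 | lithium alpha-amino alkoxide from 4 and LiN(Me)CH2CH2NMe2 (racemic at the carbinol carbon) | COc1cc(OC)c(C(O[Li])N(C)CCN(C)C)cc1OC | intermediate
6 | C6-lithiated amino alkoxide (racemic at the carbinol carbon) | COc1cc(OC)c(C(O[Li])N(C)CCN(C)C)c([Li])c1OC | intermediate
7 | 3,4,6-trimethoxy-2-[(S)-4-(tert-butyldimethylsilyloxy)pentanoyl]benzaldehyde | COc1cc(OC)c(C=O)c(C(=O)CC[C@H](C)O[Si](C)(C)C(C)(C)C)c1OC | intermediate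
8 | (4S)-4-(tert-butyldimethylsilyloxy)-1-[2-(1-hydroxy-2-methoxyethyl)-3,5,6-trimethoxyphenyl]pentan-1-one (both carbinol epimers; open form of the hemiketal) | COCC(O)c1c(OC)cc(OC)c(OC)c1C(=O)CC[C@H](C)O[Si](C)(C)C(C)(C)C | intermediate
9 | (S)-4-(tert-butyldimethylsilyloxy)-1-[3,5,6-trimethoxy-2-(methoxyacetyl)phenyl]pentan-1-one | COCC(=O)c1c(OC)cc(OC)c(OC)c1C(=O)CC[C@H](C)O[Si](C)(C)C(C)(C)C | intermediate
10 | dilithium bis-enolate of 9 (enolate geometry not defined) | COC=C(O[Li])c1c(OC)cc(OC)c(OC)c1C(O[Li])=CC[C@H](C)O[Si](C)(C)C(C)(C)C | intermediate
11 | 3,5,7,8-tetramethoxy-2-[(S)-2-(tert-butyldimethylsilyloxy)propyl]-2,3-dihydronaphthalene-1,4-dione (mixture at C2 and C3) | COc1cc(OC)c2c(c1OC)C(=O)C(C[C@H](C)O[Si](C)(C)C(C)(C)C)C(OC)C2=O | intermediate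
12 | 3,5,7,8-tetramethoxy-2-[(S)-2-(tert-butyldimethylsilyloxy)propyl]-1,4-naphthoquinone | COc1cc(OC)c2c(c1OC)C(=O)C(C[C@H](C)O[Si](C)(C)C(C)(C)C)=C(OC)C2=O | intermediate
13 | 3-hydroxy-5,7,8-trimethoxy-2-[(S)-2-(tert-butyldimethylsilyloxy)propyl]-1,4-naphthoquinone | COc1cc(OC)c2c(c1OC)C(=O)C(C[C@H](C)O[Si](C)(C)C(C)(C)C)=C(O)C2=O | intermediate
14 | 3-hydroxy-2-[(S)-2-hydroxypropyl]-5,7,8-trimethoxy-1,4-naphthoquinone | COc1cc(OC)c2c(c1OC)C(=O)C(C[C@H](C)O)=C(O)C2=O | intermediate
15 | (S)-1-(3-acetoxy-5,7,8-trimethoxy-1,4-dioxo-1,4-dihydronaphthalen-2-yl)propan-2-yl acetate | COc1cc(OC)c2c(c1OC)C(=O)C(C[C@H](C)OC(C)=O)=C(OC(C)=O)C2=O | intermediate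
16 | (S)-1-(3-hydroxy-5,7,8-trimethoxy-1,4-dioxo-1,4-dihydronaphthalen-2-yl)propan-2-yl acetate | COc1cc(OC)c2c(c1OC)C(=O)C(C[C@H](C)OC(C)=O)=C(O)C2=O | target

## Step count and least certain steps

Total: 9 steps. Longest linear sequence: 9 steps (1 → 16); aldehyde 4 enters at step 3.

Step 6 (key step). The most likely failure is aldol closure of a mono-enolate onto the neighbouring carbonyl, because this five-membered ring closure may be faster than the second deprotonation. Next in likelihood is loss of methanol from 11 by beta-elimination before it is oxidised, which would leave C3 without oxygen. Alpha-chlorination without ring closure, or coupling between molecules, are further possibilities. Trapping both enolates as silyl enol ethers as they form and regenerating the lithium enolates before oxidation would be the first adjustment of conditions.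
Fallback (known reactions only), from 7 back to 13:
- Aldehyde 7 reacts with the ylide from (methoxymethyl)triphenylphosphonium chloride and KN(SiMe3)2 (Wittig reaction) to give (S)-4-(tert-butyldimethylsilyloxy)-1-[3,5,6-trimethoxy-2-(2-methoxyvinyl)phenyl]pentan-1-one F1.
- Mild aqueous acid unmasks the arylacetaldehyde, which condenses with the methylene of the ketone (intramolecular aldol condensation) and aromatises to 5,7,8-trimethoxy-2-[(S)-2-(tert-butyldimethylsilyloxy)propyl]naphthalen-1-ol F2.
- Oxidation at the free para position with (KSO3)2NO gives 5,7,8-trimethoxy-2-[(S)-2-(tert-butyldimethylsilyloxy)propyl]-1,4-naphthoquinone F3.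
- Nucleophilic epoxidation (H2O2, Na2CO3) gives 2,3-epoxy-5,7,8-trimethoxy-2-[(S)-2-(tert-butyldimethylsilyloxy)propyl]-2,3-dihydronaphthalene-1,4-dione F4.
- Aqueous NaOH opens the epoxide at C3 and eliminates water, giving hydroxyquinone 13.

Step 3. Metalation may be poorly regioselective: the hydrogen on C3 of 4 lies between two methoxy groups and could be removed in competition with C6, or both positions could be metalated. Surplus n-BuLi also consumes part of amide 3.
Fallback, from 4 and 3 back to 9, using a stronger director and one equivalent of base:
- Oxidation of 4 with NaClO2 gives 2,4,5-trimethoxybenzoic acid F5, which is converted through its acid chloride into N,N-diethyl-2,4,5-trimethoxybenzamide F6.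
- Reduction of 3 with i-Bu2AlH gives (S)-4-(tert-butyldimethylsilyloxy)pentanal F7.
- F6 is lithiated ortho to the amide with s-BuLi/TMEDA at −78 °C and added to F7; acid-induced lactonisation gives 4,5,7-trimethoxy-3-[(S)-3-(tert-butyldimethylsilyloxy)butyl]isobenzofuran-1(3H)-one F8.
- One equivalent of MeOCH2MgCl adds to the lactone carbonyl to give 1-{2-[(4S)-4-(tert-butyldimethylsilyloxy)-1-hydroxypentyl]-3,4,6-trimethoxyphenyl}-2-methoxyethanone F9 (as its hemiketal).
- Dess–Martin oxidation of F9 gives diketone 9.

Step 7. Hydroxide may deprotonate the vinylogously acidic side-chain methylene before substitution at C3 is complete, and the silyloxy group would then be lost by elimination.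
Fallback, from 12 directly to 14: warm aqueous HCl in dioxane hydrolyses the vinylogous methyl ester through the protonated quinone and cleaves the silyl ether in the same operation. No carbanion is formed on the side chain and no new compound is involved.

Step 9. The methanolysis may not discriminate cleanly between the two acetates, or base may cause loss of acetic acid from the side chain through the same vinylogous acidity.
Fallback, from 13 to 16, which masks the enol before the acetate is introduced:
- Alkylation of 13 with 4-methoxybenzyl chloride and K2CO3 gives 3-(4-methoxybenzyloxy)-5,7,8-trimethoxy-2-[(S)-2-(tert-butyldimethylsilyloxy)propyl]-1,4-naphthoquinone F10.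
- HF·pyridine gives 2-[(S)-2-hydroxypropyl]-3-(4-methoxybenzyloxy)-5,7,8-trimethoxy-1,4-naphthoquinone F11.
- Ac2O/pyridine gives (S)-1-[3-(4-methoxybenzyloxy)-5,7,8-trimethoxy-1,4-dioxo-1,4-dihydronaphthalen-2-yl]propan-2-yl acetate F12.
- Trifluoroacetic acid in CH2Cl2 at 0 °C removes the benzyl-type group and gives 16.

## Further compounds

F1 | step 6 | (S)-4-(tert-butyldimethylsilyloxy)-1-[3,5,6-trimethoxy-2-(2-methoxyvinyl)phenyl]pentan-1-one | COC=Cc1c(OC)cc(OC)c(OC)c1C(=O)CC[C@H](C)O[Si](C)(C)C(C)(C)C
F2 | step 6 | 5,7,8-trimethoxy-2-[(S)-2-(tert-butyldimethylsilyloxy)propyl]naphthalen-1-ol | COc1cc(OC)c2ccc(C[C@H](C)O[Si](C)(C)C(C)(C)C)c(O)c2c1OC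
F3 | step 6 | 5,7,8-trimethoxy-2-[(S)-2-(tert-butyldimethylsilyloxy)propyl]-1,4-naphthoquinone | COc1cc(OC)c2c(c1OC)C(=O)C(C[C@H](C)O[Si](C)(C)C(C)(C)C)=CC2=O
F4 | step 6 | 2,3-epoxy-5,7,8-trimethoxy-2-[(S)-2-(tert-butyldimethylsilyloxy)propyl]-2,3-dihydronaphthalene-1,4-dione | COc1cc(OC)c2c(c1OC)C(=O)C1(C[C@H](C)O[Si](C)(C)C(C)(C)C)OC1C2=O
F5 | step 3 | 2,4,5-trimethoxybenzoic acid | COc1cc(OC)c(C(=O)O)cc1OC
F6 | step 3 | N,N-diethyl-2,4,5-trimethoxybenzamide | CCN(CC)C(=O)c1cc(OC)c(OC)cc1OC
F7 | step 3 | (S)-4-(tert-butyldimethylsilyloxy)pentanal | O=CCC[C@H](C)O[Si](C)(C)C(C)(C)C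
F8 | step 3 | 4,5,7-trimethoxy-3-[(S)-3-(tert-butyldimethylsilyloxy)butyl]isobenzofuran-1(3H)-one | COc1cc(OC)c2c(c1OC)C(CC[C@H](C)O[Si](C)(C)C(C)(C)C)OC2=O
F9 | step 3 | 1-{2-[(4S)-4-(tert-butyldimethylsilyloxy)-1-hydroxypentyl]-3,4,6-trimethoxyphenyl}-2-methoxyethanone | COCC(=O)c1c(OC)cc(OC)c(OC)c1C(O)CC[C@H](C)O[Si](C)(C)C(C)(C)C
F0 | step 7 | none | none
F10 | step 9 | 3-(4-methoxybenzyloxy)-5,7,8-trimethoxy-2-[(S)-2-(tert-butyldimethylsilyloxy)propyl]-1,4-naphthoquinone | COc1ccc(COC2=C(C[C@H](C)O[Si](C)(C)C(C)(C)C)C(=O)c3c(OC)c(OC)cc(OC)c3C2=O)cc1
F11 | step 9 | 2-[(S)-2-hydroxypropyl]-3-(4-methoxybenzyloxy)-5,7,8-trimethoxy-1,4-naphthoquinone | COc1ccc(COC2=C(C[C@H](C)O)C(=O)c3c(OC)c(OC)cc(OC)c3C2=O)cc1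
F12 | step 9 | (S)-1-[3-(4-methoxybenzyloxy)-5,7,8-trimethoxy-1,4-dioxo-1,4-dihydronaphthalen-2-yl]propan-2-yl acetate | COc1ccc(COC2=C(C[C@H](C)OC(C)=O)C(=O)c3c(OC)c(OC)cc(OC)c3C2=O)cc1
A1 | alternative 1 | 2-(tert-butyldimethylsilyloxy)-3-[(S)-2-(tert-butyldimethylsilyloxy)propyl]buta-1,3-diene | C=C(O[Si](C)(C)C(C)(C)C)C(=C)C[C@H](C)O[Si](C)(C)C(C)(C)C
A2 | alternative 1 | 2-methoxy-1,4-benzoquinone | COC1=CC(=O)C=CC1=O
A3 | alternative 1 | cis-2-methoxy-6-(tert-butyldimethylsilyloxy)-7-[(S)-2-(tert-butyldimethylsilyloxy)propyl]-4a,5,8,8a-tetrahydronaphthalene-1,4-dione (one cis-fused diastereomer shown) | COC1=CC(=O)[C@H]2CC(O[Si](C)(C)C(C)(C)C)=C(C[C@H](C)O[Si](C)(C)C(C)(C)C)C[C@H]2C1=O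
A4 | alternative 2 | 5,7,8-trimethoxy-3-[(S)-3-(tert-butyldimethylsilyloxy)butylidene]isochromane-1,4-dione | COc1cc(OC)c2c(c1OC)C(=O)OC(=CC[C@H](C)O[Si](C)(C)C(C)(C)C)C2=O
A5 | alternative 2 | 3-hydroxy-5,7,8-trimethoxy-2-[(S)-2-(tert-butyldimethylsilyloxy)propyl]-1,4-naphthoquinone | COc1cc(OC)c2c(c1OC)C(=O)C(C[C@H](C)O[Si](C)(C)C(C)(C)C)=C(O)C2=O
A6 | alternative 3 | 1-bromo-2,4,5-trimethoxybenzene | COc1cc(OC)c(Br)cc1OC
A7 | alternative 3 | 3-isopropoxy-4-[(S)-2-(tert-butyldimethylsilyloxy)propyl]cyclobut-3-ene-1,2-dione | CC(C)OC1=C(C[C@H](C)O[Si](C)(C)C(C)(C)C)C(=O)C1=O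
A8 | alternative 3 | 4-hydroxy-3-isopropoxy-2-[(S)-2-(tert-butyldimethylsilyloxy)propyl]-4-(2,4,5-trimethoxyphenyl)cyclobut-2-en-1-one | COc1cc(OC)c(cc1OC)C1(O)C(OC(C)C)=C(C[C@H](C)O[Si](C)(C)C(C)(C)C)C1=O
A9 | alternative 3 | 3-isopropoxy-5,7,8-trimethoxy-2-[(S)-2-(tert-butyldimethylsilyloxy)propyl]naphthalene-1,4-diol | COc1cc(OC)c2c(O)c(OC(C)C)c(C[C@H](C)O[Si](C)(C)C(C)(C)C)c(O)c2c1OC
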